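The plan cuts the benzylic C4–C4a bond between the pyran ring and benzene ring A. The aliphatic half that remains is C2 with its methyl group and oxygen, C3, C4 and the prenyl arm C1' to C4'. This half is atom for atom (R)-linalool, so the only stereocentre is bought rather than made. In one flask the vinyl group is hydroborated and the primary borane is cross-coupled with a 2-chloro-6-methyl-4-silyloxyphenyl bromide. Bromine marks C4a, and chlorine is saved for the later O1–C8a closure. The chain is then extended from the prenyl terminus. Its α-methyl (Z)-enoate calls for a phosphonopropanoate reagent, since a phosphonoacetate would leave out the C8' methyl group.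

Key step: step 3

Numbering used: chroman O1, C2, C3, C4, C4a, C5 to C8, C8a; side chain C1' to C8' counted from C2.
Assumption: commercial (R)-(−)-linalool is taken at the enantiomeric purity supplied. No bond to C2 is broken anywhere in the route, so that purity should carry through to the target.

Step 1
Reactants: 1 3-chloro-5-methylphenol
Product: 2 4-bromo-3-chloro-5-methylphenol
Conditions: NBS (1.0 equiv), MeCN, −10 °C → rt
Reagents that add atoms: N-bromosuccinimide, O=C1CCC(=O)N1Br
Why: Electrophilic aromatic bromination with NBS in a polar solvent is steered by the hydroxyl group to its para position, which the methyl and chloro groups also activate as ortho directors, so bromine should land on the future C4a.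

Step 2
Reactants: 2 4-bromo-3-chloro-5-methylphenol
Product: 3 2-bromo-1-chloro-3-methyl-5-(triisopropylsilyloxy)benzene
Conditions: TIPSCl, imidazole, DMF, rt
Reagents that add atoms: chlorotriisopropylsilane, CC(C)[Si](Cl)(C(C)C)C(C)C
Why: Imidazole-promoted O-silylation of a phenol whose two ortho positions carry only hydrogen is routine, and the bulky silyl ether should tolerate carbonate base, SeO2, cold organolithium reagents and mild acid yet leave with fluoride at the end.

Step 3
Reactants: 4 (R)-(−)-linalool [(R)-3,7-dimethylocta-1,6-dien-3-ol]; 3 2-bromo-1-chloro-3-methyl-5-(triisopropylsilyloxy)benzene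
Product: 6 (R)-1-[2-chloro-6-methyl-4-(triisopropylsilyloxy)phenyl]-3,7-dimethyloct-6-en-3-ol, via B-alkyl-9-BBN borane 5 (not isolated)
Conditions: 4 (1.5 equiv), 9-BBN (0.5 M in THF, 3.0 equiv), 0 °C → rt; then H2O, Cs2CO3 (4 equiv), 3 (1.0 equiv), Pd(dppf)Cl2 (5 mol %), THF/H2O 10:1, 65 °C
Reagents that add atoms: none
Why: The bulky dialkylborane delivers boron to the terminal vinyl carbon (future C4) of 4 by four-centre syn addition, and the second equivalent allows for slow O-borylation of the tertiary carbinol, which the aqueous base reverses. Oxidative addition of the aryl C–Br bond to zerovalent palladium (generated from Pd(dppf)Cl2) is followed by transfer of the primary alkyl group from the base-bound borate to palladium, and the wide bite angle of dppf then speeds sp3–sp2 reductive elimination past β-hydride elimination to give C4–C4a. The closest known reaction type is the one-pot hydroboration/B-alkyl Suzuki–Miyaura coupling of terminal alkenes with ortho-substituted aryl bromides. No ring is closed and no stereocentre is created, because C2 comes from the chiral pool, none of its four bonds takes part, and its configuration is therefore retained. Two chemoselectivities are required: the steric demand of 9-BBN separates the vinyl group from the trisubstituted C3'=C4' alkene by a wide rate margin, and the weaker C–Br bond together with a dppf catalyst that ignores electron-rich aryl chlorides at this temperature keeps the C–Cl bond for step 4. DMF is left out and the carbonate is used in wet THF so that the aryl silyl ether is not eroded.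

Step 4
Reactants: 6 (R)-1-[2-chloro-6-methyl-4-(triisopropylsilyloxy)phenyl]-3,7-dimethyloct-6-en-3-ol
Product: 7 (R)-2,5-dimethyl-2-(4-methylpent-3-en-1-yl)-7-(triisopropylsilyloxy)chroman
Conditions: Pd(OAc)2 (5 mol %), 2-(di-tert-butylphosphino)-1,1'-binaphthyl (6 mol %), Cs2CO3 (1.5 equiv), toluene, 90 °C
Reagents that add atoms: none
Why: In this intramolecular Buchwald–Hartwig C–O coupling the electron-rich, bulky phosphine permits insertion into the C–Cl bond and forces O1–C8a reductive elimination to the six-membered pyran, the tertiary alkoxide has no carbinol hydrogen for β-hydride elimination, and the C2–O bond is never broken, so the (R) configuration is kept.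

Step 5
Reactants: 7 (R)-2,5-dimethyl-2-(4-methylpent-3-en-1-yl)-7-(triisopropylsilyloxy)chroman
Product: 9 (E)-5-[(R)-2,5-dimethyl-7-(triisopropylsilyloxy)chroman-2-yl]-2-methylpent-2-en-1-ol, via (E)-enal 8 (not isolated)
Conditions: SeO2 (0.2 equiv), tBuOOH (5.5 M in decane, 3 equiv), salicylic acid (0.1 equiv), CH2Cl2, 0 °C → rt; then crude, NaBH4, MeOH, 0 °C
Reagents that add atoms: selenium dioxide, O=[Se]=O (oxygen carrier); tert-butyl hydroperoxide, CC(C)(C)OO (terminal oxygen source)
Why: Riley-type catalytic allylic oxidation (ene reaction, then [2,3]-sigmatropic shift) attacks the only alkene at the methyl group trans to the chain and thereby fixes the (E) geometry of C3'=C4', while the borohydride stage returns over-oxidised enal to the alcohol.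

Step 6
Reactants: 9 (E)-5-[(R)-2,5-dimethyl-7-(triisopropylsilyloxy)chroman-2-yl]-2-methylpent-2-en-1-ol
Product: 10 (R)-2-[(E)-5-bromo-4-methylpent-3-en-1-yl]-2,5-dimethyl-7-(triisopropylsilyloxy)chroman
Conditions: CBr4, PPh3, CH2Cl2, −20 → 0 °C; used at once
Reagents that add atoms: carbon tetrabromide, BrC(Br)(Br)Br
Why: The Appel reaction displaces the alkoxyphosphonium group by bromide in a neutral SN2 process at the primary allylic carbon, which should avoid allylic transposition, loss of alkene geometry and damage to the silyl ether.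

Step 7
Reactants: 11 acetaldehyde; 12 tert-butylamine
Product: 13 (E)-N-tert-butylethanimine
Conditions: neat, 0 °C; KOH pellets; distillation
Reagents that add atoms: none
Why: This is a plain aldehyde–amine condensation, and the bulky N-substituent suppresses self-condensation and shields the C=N carbon from nucleophiles in the next step.

Step 8
Reactants: 13 (E)-N-tert-butylethanimine; 10 (R)-2-[(E)-5-bromo-4-methylpent-3-en-1-yl]-2,5-dimethyl-7-(triisopropylsilyloxy)chroman
Product: 16 (E)-7-[(R)-2,5-dimethyl-7-(triisopropylsilyloxy)chroman-2-yl]-4-methylhept-4-enal, via lithio azaenolate 14 (not isolated), via alkylated aldimine 15 (not isolated)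
Conditions: 13 (1.8 equiv), LiN(iPr)2 (commercial solution), THF, −78 → 0 °C; 10, THF, −78 → 0 °C; then 1 M aq. oxalic acid, Et2O, rt
Reagents that add atoms: water, O
Why: Metalloenamine (azaenolate) alkylation delivers an acetaldehyde enolate equivalent in SN2 fashion to the primary allylic bromide and so adds C6' and C7', and mild acid hydrolysis of the C=N bond frees a γ,δ-unsaturated aldehyde that has no tendency to conjugate and keeps its silyl ether.

Step 9
Reactants: 17 methyl 2-[bis(2,2,2-trifluoroethoxy)phosphoryl]acetate
Product: 19 methyl 2-[bis(2,2,2-trifluoroethoxy)phosphoryl]propanoate (racemic), via potassium phosphonoacetate carbanion 18 (not isolated)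
Conditions: KOtBu (1.0 equiv), THF, 0 °C; MeI, 0 °C → rt
Reagents that add atoms: iodomethane, CI
Why: C-alkylation of a stabilised phosphonate carbanion with one equivalent of base limits double methylation and installs the carbon that becomes the C8' methyl group, and the new centre is of no consequence because it is deprotonated in step 10.

Step 10
Reactants: 19 methyl 2-[bis(2,2,2-trifluoroethoxy)phosphoryl]propanoate; 16 (E)-7-[(R)-2,5-dimethyl-7-(triisopropylsilyloxy)chroman-2-yl]-4-methylhept-4-enal
Product: 21 methyl (2Z,6E)-9-[(R)-2,5-dimethyl-7-(triisopropylsilyloxy)chroman-2-yl]-2,6-dimethylnona-2,6-dienoate, via potassium phosphonopropanoate carbanion 20 (not isolated)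
Conditions: 19, KN(SiMe3)2, 18-crown-6, THF, −78 °C; then 16, −78 °C
Reagents that add atoms: none
Why: In the Still–Gennari olefination the electron-poor trifluoroethyl phosphonate and the crown-sequestered potassium ion make collapse of the kinetic adduct faster than its reversal, which should place the ester cis to the chain and give the (Z)-C7'=C8' alkene.

Step 11
Reactants: 21 methyl (2Z,6E)-9-[(R)-2,5-dimethyl-7-(triisopropylsilyloxy)chroman-2-yl]-2,6-dimethylnona-2,6-dienoate
Product: 22 methyl (2Z,6E)-9-[(R)-7-hydroxy-2,5-dimethylchroman-2-yl]-2,6-dimethylnona-2,6-dienoate (target)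
Conditions: Bu4NF, AcOH, THF, 0 °C
Reagents that add atoms: none
Why: Fluoride-mediated desilylation is driven by the Si–F bond and the good phenoxide leaving group, and the acetic acid buffer should keep the methyl ester, the (Z)-enoate and C2 untouched.

Compound list
1 | 3-chloro-5-methylphenol | Cc1cc(O)cc(Cl)c1 | starting material
2 | 4-bromo-3-chloro-5-methylphenol | Cc1cc(O)cc(Cl)c1Br | intermediate
3 | 2-bromo-1-chloro-3-methyl-5-(triisopropylsilyloxy)benzene | Cc1cc(O[Si](C(C)C)(C(C)C)C(C)C)cc(Cl)c1Br | intermediate
4 | (R)-(−)-linalool | CC(C)=CCC[C@](O)(C)C=C | starting material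
5 | 1-(9-borabicyclo[3.3.1]nonan-9-yl)-3,7-dimethyloct-6-en-3-ol, drawn as the free carbinol; same spatial arrangement as 4, descriptor formally (S) because boron ranks below carbon | CC(C)=CCC[C@](O)(C)CCB1C2CCCC1CCC2 | intermediate
6 | (R)-1-[2-chloro-6-methyl-4-(triisopropylsilyloxy)phenyl]-3,7-dimethyloct-6-en-3-ol | CC(C)=CCC[C@](O)(C)CCc1c(C)cc(O[Si](C(C)C)(C(C)C)C(C)C)cc1Cl | intermediate
7 | (R)-2,5-dimethyl-2-(4-methylpent-3-en-1-yl)-7-(triisopropylsilyloxy)chroman | CC(C)=CCC[C@]1(C)CCc2c(C)cc(O[Si](C(C)C)(C(C)C)C(C)C)cc2O1 | intermediate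
8 | (E)-5-[(R)-2,5-dimethyl-7-(triisopropylsilyloxy)chroman-2-yl]-2-methylpent-2-enal | O=C/C(C)=C/CC[C@]1(C)CCc2c(C)cc(O[Si](C(C)C)(C(C)C)C(C)C)cc2O1 | intermediate
9 | (E)-5-[(R)-2,5-dimethyl-7-(triisopropylsilyloxy)chroman-2-yl]-2-methylpent-2-en-1-ol | OC/C(C)=C/CC[C@]1(C)CCc2c(C)cc(O[Si](C(C)C)(C(C)C)C(C)C)cc2O1 | intermediate
10 | (R)-2-[(E)-5-bromo-4-methylpent-3-en-1-yl]-2,5-dimethyl-7-(triisopropylsilyloxy)chroman | BrC/C(C)=C/CC[C@]1(C)CCc2c(C)cc(O[Si](C(C)C)(C(C)C)C(C)C)cc2O1 | intermediate
11 | acetaldehyde | CC=O | starting material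
12 | tert-butylamine | CC(C)(C)N | starting material
13 | (E)-N-tert-butylethanimine | C/C=N/C(C)(C)C | intermediate
14 | lithium N-tert-butyl-N-vinylamide (lithio azaenolate of 13) | [Li]N(C=C)C(C)(C)C | intermediate
15 | (1E,4E)-N-tert-butyl-7-[(R)-2,5-dimethyl-7-(triisopropylsilyloxy)chroman-2-yl]-4-methylhept-4-en-1-imine | CC(C)(C)/N=C/CC/C(C)=C/CC[C@]1(C)CCc2c(C)cc(O[Si](C(C)C)(C(C)C)C(C)C)cc2O1 | intermediate
16 | (E)-7-[(R)-2,5-dimethyl-7-(triisopropylsilyloxy)chroman-2-yl]-4-methylhept-4-enal | O=CCC/C(C)=C/CC[C@]1(C)CCc2c(C)cc(O[Si](C(C)C)(C(C)C)C(C)C)cc2O1 | intermediate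
17 | methyl 2-[bis(2,2,2-trifluoroethoxy)phosphoryl]acetate | COC(=O)CP(=O)(OCC(F)(F)F)OCC(F)(F)F | starting material
18 | potassium salt of the carbanion of 17 | [K+].COC(=O)[CH-]P(=O)(OCC(F)(F)F)OCC(F)(F)F | intermediate
19 | methyl 2-[bis(2,2,2-trifluoroethoxy)phosphoryl]propanoate (racemic) | COC(=O)C(C)P(=O)(OCC(F)(F)F)OCC(F)(F)F | intermediate
20 | potassium salt of the carbanion of 19 | [K+].COC(=O)[C-](C)P(=O)(OCC(F)(F)F)OCC(F)(F)F | intermediate
21 | methyl (2Z,6E)-9-[(R)-2,5-dimethyl-7-(triisopropylsilyloxy)chroman-2-yl]-2,6-dimethylnona-2,6-dienoate | COC(=O)/C(C)=C\CC/C(C)=C/CC[C@]1(C)CCc2c(C)cc(O[Si](C(C)C)(C(C)C)C(C)C)cc2O1 | intermediate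
22 | methyl (2Z,6E)-9-[(R)-7-hydroxy-2,5-dimethylchroman-2-yl]-2,6-dimethylnona-2,6-dienoate | COC(=O)/C(C)=C\CC/C(C)=C/CC[C@]1(C)CCc2c(C)cc(O)cc2O1 | target

Total step count: 11 (steps 7 and 9 are one-step reagent preparations on side branches).
Longest linear sequence: 9 steps (steps 1, 2, 3, 4, 5, 6, 8, 10 and 11, from 1 to 22).

Steps most likely to fail

Step 3. Oxidative addition at the doubly ortho-substituted, electron-rich C–Br bond may be sluggish. That would give the hydroxy borane time to protodeboronate and the base time to erode the silyl ether. The fallback sets out from 3 and 4 and makes the same C4–C4a bond with the alkene itself as the partner, in a Mizoroki–Heck reaction (Pd(OAc)2, P(o-tol)3, Et3N, MeCN, 90 °C). The carbinol carbon bears no hydrogen, so β-hydride elimination can only give (R,E)-1-[2-chloro-6-methyl-4-(triisopropylsilyloxy)phenyl]-3,7-dimethylocta-1,6-dien-3-ol F1. Diimide, generated from 2-nitrobenzenesulfonyl hydrazide and Et3N, should then saturate the disubstituted C3=C4 alkene in preference to the trisubstituted one without touching C–Cl. This comes back to the route at 6.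

Step 4. Insertion into the electron-rich C–Cl bond may be reluctant, or hydrodechlorination may outrun C–O reductive elimination from the crowded tertiary alkoxide. The fallback sets out from 4 and shifts the halogen pair on ring A, so that the ring closes at a C–Br bond under copper catalysis.
- Commercial 3-bromo-5-methylphenol F2 is para-iodinated (NIS, MeCN) to 3-bromo-4-iodo-5-methylphenol F3.
- F3 is silylated (TIPSCl, imidazole) to (3-bromo-4-iodo-5-methylphenoxy)triisopropylsilane F4.
- Borane 5, made from 4 as in step 3, is coupled at the C–I bond (Pd(dppf)Cl2, Cs2CO3, wet THF, 45 °C) to give (R)-1-[2-bromo-6-methyl-4-(triisopropylsilyloxy)phenyl]-3,7-dimethyloct-6-en-3-ol F5.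
- An intramolecular Ullmann-type etherification (CuI, 1,10-phenanthroline, Cs2CO3, toluene, 110 °C) forms O1–C8a and comes back to the route at 7.

Step 5. Conversion may stall, over-oxidation may spread, or the oxidant may attack the benzylic C4 and aryl methyl positions of the electron-rich chroman. The fallback sets out from 7 and rebuilds the alkene instead of oxidising its methyl group.
- Lemieux–Johnson cleavage (OsO4 cat., NaIO4, 2,6-lutidine, dioxane/H2O) gives 3-[(S)-2,5-dimethyl-7-(triisopropylsilyloxy)chroman-2-yl]propanal F6. The geometry at C2 is unchanged; only the descriptor changes.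
- Wittig olefination with the stabilised ylide ethyl 2-(triphenylphosphoranylidene)propanoate (toluene, 60 °C) gives ethyl (E)-5-[(R)-2,5-dimethyl-7-(triisopropylsilyloxy)chroman-2-yl]-2-methylpent-2-enoate F7.
- Reduction with iBu2AlH (CH2Cl2, −78 °C) comes back to the route at 9.

Further compounds
F1 | step 3 | (R,E)-1-[2-chloro-6-methyl-4-(triisopropylsilyloxy)phenyl]-3,7-dimethylocta-1,6-dien-3-ol | CC(C)=CCC[C@](O)(C)/C=C/c1c(C)cc(O[Si](C(C)C)(C(C)C)C(C)C)cc1Cl
F2 | step 4 | 3-bromo-5-methylphenol (commercial) | Cc1cc(O)cc(Br)c1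
F3 | step 4 | 3-bromo-4-iodo-5-methylphenol | Cc1cc(O)cc(Br)c1I
F4 | step 4 | (3-bromo-4-iodo-5-methylphenoxy)triisopropylsilane | Cc1cc(O[Si](C(C)C)(C(C)C)C(C)C)cc(Br)c1I
F5 | step 4 | (R)-1-[2-bromo-6-methyl-4-(triisopropylsilyloxy)phenyl]-3,7-dimethyloct-6-en-3-ol | CC(C)=CCC[C@](O)(C)CCc1c(C)cc(O[Si](C(C)C)(C(C)C)C(C)C)cc1Br
F6 | step 5 | 3-[(S)-2,5-dimethyl-7-(triisopropylsilyloxy)chroman-2-yl]propanal | O=CCC[C@]1(C)CCc2c(C)cc(O[Si](C(C)C)(C(C)C)C(C)C)cc2O1
F7 | step 5 | ethyl (E)-5-[(R)-2,5-dimethyl-7-(triisopropylsilyloxy)chroman-2-yl]-2-methylpent-2-enoate | CCOC(=O)/C(C)=C/CC[C@]1(C)CCc2c(C)cc(O[Si](C(C)C)(C(C)C)C(C)C)cc2O1
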